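**Plan**

- Numbering: cyclohexane C1(=C10H2)–C2–C3(O)–C4(i-Pr)–C5–C9, fused at C5–C9 to cyclopentane C5–C6(Ac)–C7(O)–C8–C9. Because C5–C9 is the shared bond, cutting it opens both rings to one nine-membered ring in which a C1 ketone enolate (nucleophilic at C9) faces C5, the β-carbon of a C5=C6 acetyl enone.
- Retrosynthesis, in order: the C7 and C3 ester C–O bonds; C7–O (conjugate borylation of a C6=C7 enone); C1=C10 (Wittig); then C5–C9 (transannular Michael) and C7–C8 (anionic oxy-Cope), back to a 1-vinyl-2-(3-oxobut-1-en-2-yl)cyclopentanol. Its vinyl, isopropyl and alkenyl bonds are cut back to (S)-4-silyloxycyclopentenone.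
- Forward: the cyclopentane is substituted (Negishi coupling, cuprate addition, vinyl addition), expanded to the nine-membered dienolate and closed to the cyclohexanone and cyclopentane in the same operation. The C1 methylene, the C3 ester, the C6=C7 bond, the C7 hydroxyl and the angelate follow.
- Stereochemistry: C4 from the silyloxy stereocentre of the starting enone (anti cuprate addition); C5 from C4 by allylic strain in the Michael step; C9 and C6 by equilibration α to the two ketones. C3 is carried as an equatorial silyl ether and inverted by Mitsunobu esterification; C7 comes from a chiral copper catalyst; the epoxide from Sharpless epoxidation.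

Key step: step 8

Assumption: the trans-fused diketone with the C6 acetyl group trans to C4 is taken to be the thermodynamic epimer at C9 and C6, and 15 is drawn as the open hydroxy enone although it may rest as its five-membered hemiketal.

**Step 1**
Reactants: 1 but-3-en-2-one
Product: 3 3-bromobut-3-en-2-one, via 3,4-dibromobutan-2-one 2 (not isolated)
Conditions: Br2, CH2Cl2, −78 °C; then Et3N, 0 °C
Reagents that add atoms: bromine, BrBr
Why: Bromine adds across the enone and triethylamine removes HBr through the enolate (bromination–dehydrobromination), which can only leave bromine on the α-carbon.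

**Step 2**
Reactants: 3 3-bromobut-3-en-2-one
Product: 4 2-(1-bromovinyl)-2-methyl-1,3-dioxolane
Conditions: TMSOCH2CH2OTMS, TMSOTf (cat.), CH2Cl2, −78 to −20 °C
Reagents that add atoms: 1,2-bis(trimethylsilyloxy)ethane, C[Si](C)(C)OCCO[Si](C)(C)C
Why: TMSOTf-catalysed ketalisation with the bis-silyl ether runs cold and aprotic, so the sensitive α-bromo enone should be masked without conjugate addition.

**Step 3**
Reactants: 5 (S)-4-(tert-butyldimethylsilyloxy)cyclopent-2-en-1-one
Product: 6 (S)-4-(tert-butyldimethylsilyloxy)-2-iodocyclopent-2-en-1-one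
Conditions: I2, pyridine, CH2Cl2, 0 °C to rt
Reagents that add atoms: iodine, II
Why: α-Iodination of the enone by pyridine addition, enolate iodination and elimination is standard for 4-silyloxycyclopentenones and leaves the stereocentre untouched.

**Step 4**
Reactants: 4 2-(1-bromovinyl)-2-methyl-1,3-dioxolane; 6 (S)-4-(tert-butyldimethylsilyloxy)-2-iodocyclopent-2-en-1-one
Product: 9 (S)-4-(tert-butyldimethylsilyloxy)-2-[1-(2-methyl-1,3-dioxolan-2-yl)vinyl]cyclopent-2-en-1-one, via vinyllithium 7 (not isolated), via vinylzinc chloride 8 (not isolated)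
Conditions: 4, t-BuLi (2 equiv), THF, −78 °C; ZnCl2, −78 to 0 °C; then 6, Pd(PPh3)4 (5 mol %), THF, rt
Reagents that add atoms: none
Why: Bromine–lithium exchange and transmetalation give a non-basic alkenylzinc that should couple with the α-iodoenone under palladium catalysis (Negishi coupling) without touching the enone or the silyl ether.

**Step 5**
Reactants: 9 (S)-4-(tert-butyldimethylsilyloxy)-2-[1-(2-methyl-1,3-dioxolan-2-yl)vinyl]cyclopent-2-en-1-one; 10 isopropylmagnesium chloride
Product: 12 (2R,3S,4S)-4-(tert-butyldimethylsilyloxy)-3-isopropyl-2-[1-(2-methyl-1,3-dioxolan-2-yl)vinyl]cyclopentan-1-one, via silyl enol ether 11 (not isolated)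
Conditions: i-PrMgCl, CuBr·SMe2 (10 mol %), TMSCl, THF, −78 °C; then K2CO3, MeOH, 0 °C
Reagents that add atoms: none
Why: Copper-catalysed conjugate addition of the Grignard reagent should occur at the β-carbon anti to the adjacent silyloxy group, and methanolysis of the silyl enol ether under mild base lets the doubly activated α-hydrogen settle to the 2,3-trans ketone.

**Step 6**
Reactants: 12 (2R,3S,4S)-4-(tert-butyldimethylsilyloxy)-3-isopropyl-2-[1-(2-methyl-1,3-dioxolan-2-yl)vinyl]cyclopentan-1-one; 13 vinylmagnesium bromide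
Product: 14 (1S,2R,3S,4S)-4-(tert-butyldimethylsilyloxy)-3-isopropyl-2-[1-(2-methyl-1,3-dioxolan-2-yl)vinyl]-1-vinylcyclopentan-1-ol
Conditions: CeCl3 (anhydrous), vinylMgBr, THF, −78 °C; aq. NH4Cl
Reagents that add atoms: none
Why: The organocerium reagent adds 1,2 to the easily enolised ketone from the face anti to the α-alkenyl group (organocerium carbonyl addition), placing vinyl trans to that group and OH cis to it.

**Step 7**
Reactants: 14 (1S,2R,3S,4S)-4-(tert-butyldimethylsilyloxy)-3-isopropyl-2-[1-(2-methyl-1,3-dioxolan-2-yl)vinyl]-1-vinylcyclopentan-1-ol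
Product: 15 (1S,2R,3S,4S)-4-(tert-butyldimethylsilyloxy)-3-isopropyl-2-(3-oxobut-1-en-2-yl)-1-vinylcyclopentan-1-ol
Conditions: PPTS (cat.), acetone/H2O, 40 °C
Reagents that add atoms: water, O
Why: Mild acid-catalysed ketal hydrolysis should release the enone while the silyl ether and the tertiary allylic alcohol survive.

**Step 8**
Reactants: 15 (1S,2R,3S,4S)-4-(tert-butyldimethylsilyloxy)-3-isopropyl-2-(3-oxobut-1-en-2-yl)-1-vinylcyclopentan-1-ol
Product: 20 trans-fused 6-acetyl-3-(tert-butyldimethylsilyloxy)-4-isopropylhydrindan-1-one (target numbering; H5/H9 anti, silyloxy, isopropyl and C6 equatorial, acetyl trans to C4), via potassium alkoxide 16 (not isolated), via cyclononadienone enolate 17 (not isolated), via bicyclic enolate 18 (not isolated), via kinetic diketone 19 (not isolated)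
Conditions: KH (1.5 equiv), 18-crown-6 (1.5 equiv), THF (0.01 M), 0 °C to rt; AcOH, −78 °C; then K2CO3, MeOH, rt
Reagents that add atoms: none
Why: Proposed new method: the potassium alkoxide 16 (in equilibrium with its hemiketal) undergoes an anionic oxy-Cope rearrangement through the chair transition state open to the trans-dialkenyl arrangement, breaking C1–C5 and forming C7–C8 to give the nine-membered dienolate 17, whose C9 then adds across the ring to C5 of the acetyl-activated C5=C6 bond (transannular Michael addition) to give 18. The closest known reactions are anionic oxy-Cope ring expansions of 1,2-dialkenylcycloalkanols to medium-ring enolates and transannular Michael additions of medium-ring enolates, which have not been run as one cascade on this substitution pattern. The single C5–C9 bond closes the cyclohexanone in the 6-(enolendo)-exo-trig mode and the cyclopentane in the formally disfavoured 5-(enolexo)-endo-trig mode, which the favoured six-ring closure and the transannular proximity of C9 and C5 carry. C5 is controlled by the C4 stereocentre: allylic 1,3-strain keeps H4 in the enone plane, so C9, tethered through C1–C2–C3, bonds anti to the isopropyl group and leaves isopropyl and C6 trans-diequatorial. C9 and C6 each lie α to a ketone and are set by the closing K2CO3/MeOH equilibration to the trans ring fusion and to the acetyl group trans to C4, whichever ring fusion the cascade delivers kinetically. The step needs the [3,3] shift to outrun enolisation, oxa-Michael addition and oligomerisation of the enone and needs the C3 oxygen to stay in place, which high dilution, the crown ether and the equatorial silyloxy group (poorly aligned for β-elimination) are meant to secure.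

**Step 9**
Reactants: 20 trans-fused 6-acetyl-3-(tert-butyldimethylsilyloxy)-4-isopropylhydrindan-1-one
Product: 21 6-acetyl-3-(tert-butyldimethylsilyloxy)-4-isopropyl-1-methylenehydrindane (same configuration)
Conditions: Ph3PCH3Br, KOt-Bu, THF, 0 °C; then 20 (ylide 1.2 equiv), −78 to 0 °C
Reagents that add atoms: methyltriphenylphosphonium bromide, C[P+](c1ccccc1)(c1ccccc1)c1ccccc1.[Br-]
Why: Wittig methylenation is expected to take the cyclohexanone carbonyl, which is intrinsically far more electrophilic than the α-branched acetyl group, and the basic ylide can only reinforce the thermodynamic configurations at C9 and C6.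

**Step 10**
Reactants: 21 6-acetyl-3-(tert-butyldimethylsilyloxy)-4-isopropyl-1-methylenehydrindane
Product: 22 6-acetyl-4-isopropyl-1-methylenehydrindan-3-ol (equatorial OH, trans to isopropyl)
Conditions: HF·pyridine, pyridine, THF, 0 °C to rt
Reagents that add atoms: none
Why: Buffered fluoride cleavage of the secondary silyl ether (desilylation) should leave the ketone and the exocyclic alkene untouched.

**Step 11**
Reactants: 23 angelic acid ((Z)-2-methylbut-2-enoic acid)
Product: 24 (Z)-2-methylbut-2-en-1-ol
Conditions: LiAlH4, Et2O, 0 °C to rt; aqueous work-up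
Reagents that add atoms: none
Why: Hydride reduction of the alkyl-substituted unsaturated acid (LiAlH4 reduction) should give the allylic alcohol without Z/E isomerisation.

**Step 12**
Reactants: 24 (Z)-2-methylbut-2-en-1-ol
Product: 25 ((2R,3S)-2,3-dimethyloxiran-2-yl)methanol
Conditions: Ti(Oi-Pr)4 (cat.), D-(−)-diethyl tartrate (cat.), t-BuOOH, 4 Å MS, CH2Cl2, −20 °C
Reagents that add atoms: tert-butyl hydroperoxide, CC(C)(C)OO
Why: Sharpless asymmetric epoxidation with the D-(−)-tartrate should deliver oxygen to the alkene face that gives the (2R,3S)-epoxy alcohol, the Z geometry fixing the two methyl groups trans.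

**Step 13**
Reactants: 25 ((2R,3S)-2,3-dimethyloxiran-2-yl)methanol
Product: 26 (2S,3S)-2,3-dimethyloxirane-2-carboxylic acid
Conditions: TEMPO (cat.), PhI(OAc)2, MeCN/H2O, rt
Reagents that add atoms: water, O
Why: TEMPO/PhI(OAc)2 oxidation in aqueous acetonitrile takes the primary alcohol through the aldehyde hydrate to the acid under conditions that epoxides tolerate.

**Step 14**
Reactants: 22 6-acetyl-4-isopropyl-1-methylenehydrindan-3-ol; 26 (2S,3S)-2,3-dimethyloxirane-2-carboxylic acid
Product: 27 6-acetyl-4-isopropyl-1-methylenehydrindan-3-yl (2S,3S)-2,3-dimethyloxirane-2-carboxylate (axial ester, cis to isopropyl)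
Conditions: PPh3, DIAD, THF, 0 °C to rt
Reagents that add atoms: none
Why: Mitsunobu esterification should displace the activated equatorial C3 oxygen with inversion by the carboxylate of 26 (an acid comparable in strength to 4-nitrobenzoic acid), the equatorial leaving group having no antiperiplanar hydrogen for elimination and the axial approach meeting only H5 because C1 is trigonal.

**Step 15**
Reactants: 27 6-acetyl-4-isopropyl-1-methylenehydrindan-3-yl (2S,3S)-2,3-dimethyloxirane-2-carboxylate
Product: 28 6-acetyl-4-isopropyl-1-methylenehydrind-6-en-3-yl (2S,3S)-2,3-dimethyloxirane-2-carboxylate (C6=C7 enone)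
Conditions: IBX (2.5 equiv), DMSO/toluene, 70 °C
Reagents that add atoms: none
Why: IBX-mediated α,β-dehydrogenation of the ketone can only unsaturate the C6 side of the acetyl group and should give the C6=C7 enone and not the more strained tetrasubstituted C5=C6 isomer.

**Step 16**
Reactants: 28 6-acetyl-4-isopropyl-1-methylenehydrind-6-en-3-yl (2S,3S)-2,3-dimethyloxirane-2-carboxylate
Product: 30 6-acetyl-7-hydroxy-4-isopropyl-1-methylenehydrindan-3-yl (2S,3S)-2,3-dimethyloxirane-2-carboxylate (C7–OH cis to acetyl and to the C9–C1 bond), via boronate 29 (not isolated)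
Conditions: B2pin2, CuCl (5 mol %), Josiphos [1-[2-(diphenylphosphino)ferrocenyl]ethyldicyclohexylphosphine] (6 mol %), NaOt-Bu (10 mol %), MeOH (2 equiv), THF, rt; then NaBO3·4H2O, THF/H2O, rt
Reagents that add atoms: sodium perborate, [Na+].[O-]OB=O
Why: Copper-catalysed conjugate borylation puts boron on C7 under control of the chiral bisphosphine (the ligand antipode used is to be the one that adds syn to the C9–C1 bond, the ring itself offering little bias), C6 is protonated anti to boron into the thermodynamically preferred acetyl orientation, and perborate replaces boron by OH with retention.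

**Step 17**
Reactants: 30 6-acetyl-7-hydroxy-4-isopropyl-1-methylenehydrindan-3-yl (2S,3S)-2,3-dimethyloxirane-2-carboxylate; 23 angelic acid
Product: 32 CNP0300602.1, via mixed anhydride 31 (not isolated)
Conditions: 23, 2,4,6-trichlorobenzoyl chloride, Et3N, toluene, rt; then 30, toluene, 75 °C (no DMAP)
Reagents that add atoms: none
Why: Acylation of the C7 hydroxyl by the preformed mixed anhydride (Yamaguchi esterification without nucleophilic catalyst) should transfer the angeloyl group without Z-to-E isomerisation.

**Compound list**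

1 | but-3-en-2-one | CC(=O)C=C | starting material
2 | 3,4-dibromobutan-2-one | CC(=O)C(Br)CBr | intermediate
3 | 3-bromobut-3-en-2-one | CC(=O)C(Br)=C | intermediate
4 | 2-(1-bromovinyl)-2-methyl-1,3-dioxolane | C=C(Br)C1(C)OCCO1 | intermediate
5 | (S)-4-(tert-butyldimethylsilyloxy)cyclopent-2-en-1-one | O=C1C=C[C@@H](O[Si](C)(C)C(C)(C)C)C1 | starting material
6 | (S)-4-(tert-butyldimethylsilyloxy)-2-iodocyclopent-2-en-1-one | O=C1C(I)=C[C@@H](O[Si](C)(C)C(C)(C)C)C1 | intermediate
7 | [1-(2-methyl-1,3-dioxolan-2-yl)vinyl]lithium | [Li]C(=C)C1(C)OCCO1 | intermediate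
8 | chloro[1-(2-methyl-1,3-dioxolan-2-yl)vinyl]zinc | Cl[Zn]C(=C)C1(C)OCCO1 | intermediate
9 | (S)-4-(tert-butyldimethylsilyloxy)-2-[1-(2-methyl-1,3-dioxolan-2-yl)vinyl]cyclopent-2-en-1-one | O=C1C(C(=C)C2(C)OCCO2)=C[C@@H](O[Si](C)(C)C(C)(C)C)C1 | intermediate
10 | isopropylmagnesium chloride | CC(C)[Mg]Cl | starting material
11 | trimethylsilyl enol ether of 12 (isopropyl trans to the silyloxy group) | C[Si](C)(C)OC1=C(C(=C)C2(C)OCCO2)[C@H](C(C)C)[C@@H](O[Si](C)(C)C(C)(C)C)C1 | intermediate
12 | (2R,3S,4S)-4-(tert-butyldimethylsilyloxy)-3-isopropyl-2-[1-(2-methyl-1,3-dioxolan-2-yl)vinyl]cyclopentan-1-one | O=C1C[C@H](O[Si](C)(C)C(C)(C)C)[C@@H](C(C)C)[C@@H]1C(=C)C2(C)OCCO2 | intermediate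
13 | vinylmagnesium bromide | C=C[Mg]Br | starting material
14 | (1S,2R,3S,4S)-4-(tert-butyldimethylsilyloxy)-3-isopropyl-2-[1-(2-methyl-1,3-dioxolan-2-yl)vinyl]-1-vinylcyclopentan-1-ol | C=C[C@@]1(O)C[C@H](O[Si](C)(C)C(C)(C)C)[C@@H](C(C)C)[C@@H]1C(=C)C2(C)OCCO2 | intermediate
15 | (1S,2R,3S,4S)-4-(tert-butyldimethylsilyloxy)-3-isopropyl-2-(3-oxobut-1-en-2-yl)-1-vinylcyclopentan-1-ol | C=C[C@@]1(O)C[C@H](O[Si](C)(C)C(C)(C)C)[C@@H](C(C)C)[C@@H]1C(=C)C(C)=O | intermediate
16 | potassium alkoxide of 15 | C=C[C@@]1([O-])C[C@H](O[Si](C)(C)C(C)(C)C)[C@@H](C(C)C)[C@@H]1C(=C)C(C)=O.[K+] | intermediate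
17 | potassium 6-acetyl-3-(tert-butyldimethylsilyloxy)-4-isopropylcyclonona-1(9),5-dien-1-olate (target numbering; both ring double bonds trans within the ring) | [O-]/C1=C\CC/C(C(C)=O)=C/[C@H](C(C)C)[C@@H](O[Si](C)(C)C(C)(C)C)C1.[K+] | intermediate
18 | potassium enolate of the C6 acetyl group of the bicyclic diketone (C9 as formed) | O=C1C[C@H](O[Si](C)(C)C(C)(C)C)[C@@H](C(C)C)[C@@H]2C(=C(C)[O-])CCC12.[K+] | intermediate
19 | 6-acetyl-3-(tert-butyldimethylsilyloxy)-4-isopropylhydrindan-1-one as first protonated (C6 and C9 not yet equilibrated) | O=C1C[C@H](O[Si](C)(C)C(C)(C)C)[C@@H](C(C)C)[C@@H]2C(C(C)=O)CCC12 | intermediate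
20 | trans-fused 6-acetyl-3-(tert-butyldimethylsilyloxy)-4-isopropylhydrindan-1-one (silyloxy, isopropyl and C6 equatorial, acetyl trans to C4) | O=C1C[C@H](O[Si](C)(C)C(C)(C)C)[C@@H](C(C)C)[C@@H]2[C@@H](C(C)=O)CC[C@@H]12 | intermediate
21 | 6-acetyl-3-(tert-butyldimethylsilyloxy)-4-isopropyl-1-methylenehydrindane | C=C1C[C@H](O[Si](C)(C)C(C)(C)C)[C@@H](C(C)C)[C@@H]2[C@@H](C(C)=O)CC[C@@H]12 | intermediate
22 | 6-acetyl-4-isopropyl-1-methylenehydrindan-3-ol (equatorial OH, trans to isopropyl) | C=C1C[C@H](O)[C@@H](C(C)C)[C@@H]2[C@@H](C(C)=O)CC[C@@H]12 | intermediate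
23 | angelic acid, (Z)-2-methylbut-2-enoic acid | C/C=C(/C)C(=O)O | starting material
24 | (Z)-2-methylbut-2-en-1-ol | C/C=C(/C)CO | intermediate
25 | ((2R,3S)-2,3-dimethyloxiran-2-yl)methanol | OC[C@@]1(C)O[C@H]1C | intermediate
26 | (2S,3S)-2,3-dimethyloxirane-2-carboxylic acid | OC(=O)[C@@]1(C)O[C@H]1C | intermediate
27 | 6-acetyl-4-isopropyl-1-methylenehydrindan-3-yl (2S,3S)-2,3-dimethyloxirane-2-carboxylate (axial ester, cis to isopropyl) | C=C1C[C@@H](OC(=O)[C@@]3(C)O[C@H]3C)[C@@H](C(C)C)[C@@H]2[C@@H](C(C)=O)CC[C@@H]12 | intermediate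
28 | 6-acetyl-4-isopropyl-1-methylenehydrind-6-en-3-yl (2S,3S)-2,3-dimethyloxirane-2-carboxylate | C=C1C[C@@H](OC(=O)[C@@]3(C)O[C@H]3C)[C@@H](C(C)C)[C@@H]2C(C(C)=O)=CC[C@@H]12 | intermediate
29 | 7-(pinacolboryl) ketone (boron cis to acetyl) | C=C1C[C@@H](OC(=O)[C@@]3(C)O[C@H]3C)[C@@H](C(C)C)[C@@H]2[C@@H](C(C)=O)[C@@H](B4OC(C)(C)C(C)(C)O4)C[C@@H]12 | intermediate
30 | 6-acetyl-7-hydroxy-4-isopropyl-1-methylenehydrindan-3-yl (2S,3S)-2,3-dimethyloxirane-2-carboxylate (OH cis to acetyl) | C=C1C[C@@H](OC(=O)[C@@]3(C)O[C@H]3C)[C@@H](C(C)C)[C@@H]2[C@@H](C(C)=O)[C@@H](O)C[C@@H]12 | intermediate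
31 | (Z)-2-methylbut-2-enoic 2,4,6-trichlorobenzoic anhydride | C/C=C(/C)C(=O)OC(=O)c1c(Cl)cc(Cl)cc1Cl | intermediate
32 | CNP0300602.1: 6-acetyl-7-angeloyloxy-4-isopropyl-1-methylenehydrindan-3-yl (2S,3S)-2,3-dimethyloxirane-2-carboxylate (trans-fused; C3 ester axial and cis to isopropyl; acetyl trans to C4; C7 ester cis to acetyl) | C=C1C[C@@H](OC(=O)[C@@]2(C)O[C@H]2C)[C@@H](C(C)C)[C@@H]2[C@@H](C(C)=O)[C@@H](OC(=O)/C(C)=C\C)C[C@@H]12 | target

**Count and risks**

Total: 17 steps. Longest linear sequence: 13 steps (from 1 through steps 1, 2, 4–10 and 14–17 to 32).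

1. Step 8. The enone may be lost to base-initiated oligomerisation or enolisation before the [3,3] shift, or the nine-membered dienolate may fail to close across the ring. Fallback with the two events separated: starting from 14, with the acetyl group still masked, KH/18-crown-6 in THF brings about the plain anionic oxy-Cope ring expansion, and protonation gives the cyclononenone ketal F1. PPTS in wet acetone then releases the enone to give the cyclononene-dione F2. K2CO3 in MeOH effects the transannular Michael addition together with the C9/C6 equilibration, and the route is rejoined at 20.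

2. Step 16. Facial selectivity in the borylation may be poor, because the catalyst has to override the torsional preference of the cyclopentene for attack on the face of C9–H. Fallback by substrate control and inversion: starting from 28, borylation with an achiral catalyst (CuCl, Xantphos, NaOt-Bu, B2pin2, MeOH) and perborate oxidation is allowed to follow the ring's own preference and should give the C7-epimeric alcohol F3. Mitsunobu reaction of F3 with angelic acid 23 (PPh3, DIAD) then inverts C7 while forming the ester and arrives directly at 32.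

3. Step 14. Elimination or simple non-reaction may occur, because a hindered carboxylate has to displace an activated oxygen next to the isopropyl-bearing carbon. Fallback by two-stage inversion: starting from 22, Mitsunobu reaction with 4-nitrobenzoic acid should give the inverted 4-nitrobenzoate F4. K2CO3 in MeOH removes the ester to give the axial alcohol F5. Acylation of F5 with 26 (2,4,6-trichlorobenzoyl chloride, Et3N, DMAP) rejoins the route at 27.

**Further compounds**

F1 | step 8 | 3-(tert-butyldimethylsilyloxy)-4-isopropyl-6-(2-methyl-1,3-dioxolan-2-yl)cyclonon-5-en-1-one (target numbering; ring double bond trans) | O=C1CCC/C(C2(C)OCCO2)=C/[C@H](C(C)C)[C@@H](O[Si](C)(C)C(C)(C)C)C1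
F2 | step 8 | 6-acetyl-3-(tert-butyldimethylsilyloxy)-4-isopropylcyclonon-5-en-1-one (target numbering; ring double bond trans) | O=C1CCC/C(C(C)=O)=C/[C@H](C(C)C)[C@@H](O[Si](C)(C)C(C)(C)C)C1
F3 | step 16 | 7-epi-30 (C7–OH trans to acetyl) | C=C1C[C@@H](OC(=O)[C@@]3(C)O[C@H]3C)[C@@H](C(C)C)[C@@H]2[C@@H](C(C)=O)[C@H](O)C[C@@H]12
F4 | step 14 | 6-acetyl-4-isopropyl-1-methylenehydrindan-3-yl 4-nitrobenzoate (axial ester, cis to isopropyl) | C=C1C[C@@H](OC(=O)c3ccc(cc3)[N+](=O)[O-])[C@@H](C(C)C)[C@@H]2[C@@H](C(C)=O)CC[C@@H]12
F5 | step 14 | 6-acetyl-4-isopropyl-1-methylenehydrindan-3-ol (axial OH, cis to isopropyl) | C=C1C[C@@H](O)[C@@H](C(C)C)[C@@H]2[C@@H](C(C)=O)CC[C@@H]12
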